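**Retrosynthetic overview**

1. Target ⇐ selective acetylation of the primary C13–OH; butenolide and C6 ⇐ C1–OH-directed 1,2-reduction and lactonisation of a ten-membered keto ester.
2. Ten-membered ring ⇐ electroreductive nickel-catalysed ring expansion: an alkenyl triflate (C7) adds to the carbonyl (C6) of a seven-membered lactone, which then opens and frees C1–OH.
3. Alkenyl triflate side chain ⇐ β-keto ester dianion alkylation (C8–C9 bond) of an allylic chloride, then Z-selective enol triflation.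
4. Seven-membered lactone (C1–C6, C9, C10, C14, C15, Z-alkene, C1 and C3 stereocentres) ⇐ Baeyer–Villiger oxidation of a 4-acetoxy enone made from (R)-carvone.
5. Ring order: cyclohexene (bought) → oxepinone → oxa-bridged bicycle → cyclodecane → fused butenolide.

Assumption: positions are given in germacrane numbering (C1–C15; C12 lactone carbonyl, C13 acetoxymethyl carbon, C14 exocyclic methylene, C15 methyl), and 1, 7 and all reagents are commercial.

**Route**

Step 1
Reactants: 1 (R)-(−)-carvone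
Product: 2 (5R)-5-(3-chloroprop-1-en-2-yl)-2-methylcyclohex-2-en-1-one
Conditions: Ca(OCl)2, CO2 (dry ice), CH2Cl2/H2O, 0 °C
Reagents that add atoms: calcium hypochlorite Ca(OCl)2, [Ca+2].[O-]Cl.[O-]Cl
Why: Ene-type allylic chlorination by HOCl attacks only the electron-rich isopropenyl group, giving the 2-(chloromethyl)allyl unit (future C9, C10, C14) and leaving the stereocentre untouched.

Step 2
Reactants: 2 (5R)-5-(3-chloroprop-1-en-2-yl)-2-methylcyclohex-2-en-1-one
Product: 3 (1R,5R)-5-(3-chloroprop-1-en-2-yl)-2-methylcyclohex-2-en-1-ol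
Conditions: NaBH4, CeCl3·7H2O, MeOH, −78 → 0 °C
Reagents that add atoms: none
Why: Luche 1,2-reduction; axial hydride attack controlled by the C5 substituent gives the cis alcohol (1R), as in the carvone to cis-carveol reduction.

Step 3
Reactants: 3 (1R,5R)-5-(3-chloroprop-1-en-2-yl)-2-methylcyclohex-2-en-1-ol
Product: 4 (1S,5R)-5-(3-chloroprop-1-en-2-yl)-2-methylcyclohex-2-en-1-yl acetate
Conditions: AcOH, PPh3, DIAD, THF, 0 °C → rt
Reagents that add atoms: acetic acid, CC(=O)O
Why: Mitsunobu esterification with inversion turns the cis alcohol into the trans acetate; this carbon is C3 of the target, now S and already acetylated.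

Step 4
Reactants: 4 (1S,5R)-5-(3-chloroprop-1-en-2-yl)-2-methylcyclohex-2-en-1-yl acetate
Product: 5 (1S,5R)-5-(3-chloroprop-1-en-2-yl)-2-methyl-4-oxocyclohex-2-en-1-yl acetate
Conditions: CrO3, 3,5-dimethylpyrazole, CH2Cl2, −20 °C
Reagents that add atoms: chromium trioxide CrO3, O=[Cr](=O)=O
Why: Allylic oxidation of the only ring methylene next to the trisubstituted alkene gives the enone (future C6 carbonyl); no stereocentre is touched.

Step 5
Reactants: 5 (1S,5R)-5-(3-chloroprop-1-en-2-yl)-2-methyl-4-oxocyclohex-2-en-1-yl acetate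
Product: 6 (5S,7R)-7-(3-chloroprop-1-en-2-yl)-4-methyl-2-oxo-2,5,6,7-tetrahydrooxepin-5-yl acetate
Conditions: mCPBA (2 equiv), TFA (1 equiv), CH2Cl2, 0 °C → rt
Reagents that add atoms: 3-chloroperbenzoic acid, OOC(=O)c1cccc(Cl)c1
Why: Acid-accelerated Baeyer–Villiger oxidation; the secondary, allylic carbon migrates with retention in preference to the vinyl carbon, which places oxygen on C1 (R). The exocyclic alkene is deactivated towards epoxidation by its CH2Cl and α-acyl neighbours.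

Step 6
Reactants: 7 methyl 3-hydroxypropanoate
Product: 8 methyl 3-[(tert-butyldimethylsilyl)oxy]propanoate
Conditions: TBSCl, imidazole, DMF, rt
Reagents that add atoms: tert-butyldimethylsilyl chloride, CC(C)(C)[Si](C)(C)Cl
Why: Standard silylation of a primary alcohol; the silyl ether carries the future C13 oxygen through the basic and reductive steps.

Step 7
Reactants: 8 methyl 3-[(tert-butyldimethylsilyl)oxy]propanoate
Product: 9 methyl 2-{[(tert-butyldimethylsilyl)oxy]methyl}-3-oxobutanoate (racemic)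
Conditions: LDA (2.1 equiv), THF, −78 °C; AcCl (1.0 equiv), −78 °C; NH4Cl (aq)
Reagents that add atoms: acetyl chloride, CC(Cl)=O
Why: Claisen-type C-acylation of the lithium ester enolate at −78 °C (β-silyloxide elimination is slow there) gives the β-keto ester that holds C7, C8, C11, C12 and C13.

Step 8
Reactants: 6 (5S,7R)-7-(3-chloroprop-1-en-2-yl)-4-methyl-2-oxo-2,5,6,7-tetrahydrooxepin-5-yl acetate; 9 methyl 2-{[(tert-butyldimethylsilyl)oxy]methyl}-3-oxobutanoate
Product: 10 methyl 6-[(5S,7R)-5-acetoxy-4-methyl-2-oxo-2,5,6,7-tetrahydrooxepin-7-yl]-2-{[(tert-butyldimethylsilyl)oxy]methyl}-3-oxohept-6-enoate (C2 epimers)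
Conditions: 9 (1.3 equiv), NaH, THF, 0 °C; n-BuLi, −20 °C; then 6, nBu4NI (cat.), −78 → −20 °C; NH4Cl (aq)
Reagents that add atoms: none
Why: Weiler dianion γ-alkylation forms the C8–C9 bond; SN2 and SN2′ attack on the 2-substituted allyl chloride give the same product, and alkylation is faster than addition to the lactone or acetate at low temperature.

Step 9
Reactants: 10 methyl 6-[(5S,7R)-5-acetoxy-4-methyl-2-oxo-2,5,6,7-tetrahydrooxepin-7-yl]-2-{[(tert-butyldimethylsilyl)oxy]methyl}-3-oxohept-6-enoate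
Product: 11 methyl (2Z)-6-[(5S,7R)-5-acetoxy-4-methyl-2-oxo-2,5,6,7-tetrahydrooxepin-7-yl]-2-{[(tert-butyldimethylsilyl)oxy]methyl}-3-{[(trifluoromethyl)sulfonyl]oxy}hepta-2,6-dienoate
Conditions: NaH (1.05 equiv), THF, 0 °C; Tf2O, −78 °C
Reagents that add atoms: trifluoromethanesulfonic anhydride, O=S(=O)(OS(=O)(=O)C(F)(F)F)C(F)(F)F
Why: O-sulfonylation of the chelated sodium enolate of the β-keto ester gives the Z enol triflate (OTf cis to CO2Me), the geometry needed later for lactonisation; only the most acidic C–H is deprotonated.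

Step 10
Reactants: 11 methyl (2Z)-6-[(5S,7R)-5-acetoxy-4-methyl-2-oxo-2,5,6,7-tetrahydrooxepin-7-yl]-2-{[(tert-butyldimethylsilyl)oxy]methyl}-3-{[(trifluoromethyl)sulfonyl]oxy}hepta-2,6-dienoate
Product: 13 methyl (2Z)-2-[(3Z,5S,7R)-5-acetoxy-7-hydroxy-4-methyl-8-methylidene-2-oxocyclodec-3-en-1-ylidene]-3-[(tert-butyldimethylsilyl)oxy]propanoate, via oxa-bridged hemiketal 12 (not isolated)
Conditions: NiBr2·DME (10 mol %), 4,4′-di-tert-butyl-2,2′-bipyridine (12 mol %), nBu4NBr (0.1 M), DMF, Zn anode, RVC cathode, undivided cell, 4 mA (2.2 F/mol), 0.01 M, rt; NH4Cl (aq)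
Reagents that add atoms: none
Why: Proposed new method: electroreductive nickel-catalysed intramolecular alkenylation of a lactone carbonyl with ring expansion. Zerovalent nickel inserts into the alkenyl C–OTf bond, cathodic reduction gives a nucleophilic alkenyl monovalent nickel species, and C7 adds to the lactone C=O through a seven-membered transition state; the resulting bridged hemiketal alkoxide 12 is held by Zn2+ from the anode and opens on work-up to the ten-membered hydroxy ketone, with the C1–O bond (R) and the triflate alkene geometry kept. The closest known reactions are nickel-catalysed reductive additions of aryl and alkenyl halides to ketones and aldehydes (chemical or cathodic reductant), cyclisation of alkenylnickel species onto esters, and stoichiometric ring expansion of lactones by tethered organometallics.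

Step 11
Reactants: 13 methyl (2Z)-2-[(3Z,5S,7R)-5-acetoxy-7-hydroxy-4-methyl-8-methylidene-2-oxocyclodec-3-en-1-ylidene]-3-[(tert-butyldimethylsilyl)oxy]propanoate
Product: 16 (7R,9S,10Z,11aR)-7-hydroxy-3-(hydroxymethyl)-10-methyl-6-methylidene-2-oxo-2,4,5,6,7,8,9,11a-octahydrocyclodeca[b]furan-9-yl acetate, via hydroxy ester 14 (not isolated), via silyl butenolide 15 (not isolated)
Conditions: NaBH(OAc)3, AcOH/MeCN 1:1, −20 °C → rt; then HF·pyridine, 0 °C → rt
Reagents that add atoms: none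
Why: Evans–Saksena-type hydroxyl-directed reduction; boron bound to C1–O delivers hydride across the ring along the path the C1 oxygen took to C6 in 6 and 12, so H-6 ends on the C1–O side and C6 is R. The Z γ-hydroxy enoate 14 then lactonises to the butenolide and HF removes the primary silyl ether.

Step 12
Reactants: 16 (7R,9S,10Z,11aR)-7-hydroxy-3-(hydroxymethyl)-10-methyl-6-methylidene-2-oxo-2,4,5,6,7,8,9,11a-octahydrocyclodeca[b]furan-9-yl acetate
Product: 17 [(7R,9S,10Z,11aR)-9-acetoxy-7-hydroxy-10-methyl-6-methylidene-2-oxo-2,4,5,6,7,8,9,11a-octahydrocyclodeca[b]furan-3-yl]methyl acetate (CNP0227830.1)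
Conditions: AcCl (1.1 equiv), 2,4,6-collidine, CH2Cl2, −78 °C
Reagents that add atoms: acetyl chloride, CC(Cl)=O
Why: Kinetically selective acylation of the primary allylic C13–OH over the hindered secondary C1–OH; no stereocentre is involved.

**Compound list**

1 | (R)-(−)-carvone, (5R)-2-methyl-5-(prop-1-en-2-yl)cyclohex-2-en-1-one | CC1=CC[C@H](CC1=O)C(C)=C | starting material
2 | (5R)-5-(3-chloroprop-1-en-2-yl)-2-methylcyclohex-2-en-1-one | CC1=CC[C@H](CC1=O)C(=C)CCl | intermediate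
3 | (1R,5R)-5-(3-chloroprop-1-en-2-yl)-2-methylcyclohex-2-en-1-ol | CC1=CC[C@H](C[C@H]1O)C(=C)CCl | intermediate
4 | (1S,5R)-5-(3-chloroprop-1-en-2-yl)-2-methylcyclohex-2-en-1-yl acetate | CC1=CC[C@H](C[C@@H]1OC(C)=O)C(=C)CCl | intermediate
5 | (1S,5R)-5-(3-chloroprop-1-en-2-yl)-2-methyl-4-oxocyclohex-2-en-1-yl acetate | CC1=CC(=O)[C@H](C[C@@H]1OC(C)=O)C(=C)CCl | intermediate
6 | (5S,7R)-7-(3-chloroprop-1-en-2-yl)-4-methyl-2-oxo-2,5,6,7-tetrahydrooxepin-5-yl acetate | CC1=CC(=O)O[C@H](C[C@@H]1OC(C)=O)C(=C)CCl | intermediate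
7 | methyl 3-hydroxypropanoate | COC(=O)CCO | starting material
8 | methyl 3-[(tert-butyldimethylsilyl)oxy]propanoate | COC(=O)CCO[Si](C)(C)C(C)(C)C | intermediate
9 | methyl 2-{[(tert-butyldimethylsilyl)oxy]methyl}-3-oxobutanoate (racemic) | CC(=O)C(CO[Si](C)(C)C(C)(C)C)C(=O)OC | intermediate
10 | methyl 6-[(5S,7R)-5-acetoxy-4-methyl-2-oxo-2,5,6,7-tetrahydrooxepin-7-yl]-2-{[(tert-butyldimethylsilyl)oxy]methyl}-3-oxohept-6-enoate (C2 epimers) | CC1=CC(=O)O[C@H](C[C@@H]1OC(C)=O)C(=C)CCC(=O)C(CO[Si](C)(C)C(C)(C)C)C(=O)OC | intermediate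
11 | methyl (2Z)-6-[(5S,7R)-5-acetoxy-4-methyl-2-oxo-2,5,6,7-tetrahydrooxepin-7-yl]-2-{[(tert-butyldimethylsilyl)oxy]methyl}-3-{[(trifluoromethyl)sulfonyl]oxy}hepta-2,6-dienoate | CC1=CC(=O)O[C@H](C[C@@H]1OC(C)=O)C(=C)CC/C(OS(=O)(=O)C(F)(F)F)=C(\CO[Si](C)(C)C(C)(C)C)C(=O)OC | intermediate
12 | oxa-bridged hemiketal of 13 (C6 carries OH and an O bridge to C1; 11-oxabicyclo[4.4.1]undecane core, other substituents as in 13) | CC1=C[C@]2(O)O[C@H](C[C@@H]1OC(C)=O)C(=C)CC/C2=C(\CO[Si](C)(C)C(C)(C)C)C(=O)OC | intermediate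
13 | methyl (2Z)-2-[(3Z,5S,7R)-5-acetoxy-7-hydroxy-4-methyl-8-methylidene-2-oxocyclodec-3-en-1-ylidene]-3-[(tert-butyldimethylsilyl)oxy]propanoate | C=C1CC/C(=C(\CO[Si](C)(C)C(C)(C)C)C(=O)OC)C(=O)/C=C(/C)[C@@H](OC(C)=O)C[C@H]1O | intermediate
14 | methyl (2Z)-2-[(2R,3Z,5S,7R)-5-acetoxy-2,7-dihydroxy-4-methyl-8-methylidenecyclodec-3-en-1-ylidene]-3-[(tert-butyldimethylsilyl)oxy]propanoate | C=C1CC/C(=C(\CO[Si](C)(C)C(C)(C)C)C(=O)OC)[C@H](O)/C=C(/C)[C@@H](OC(C)=O)C[C@H]1O | intermediate
15 | (7R,9S,10Z,11aR)-3-{[(tert-butyldimethylsilyl)oxy]methyl}-7-hydroxy-10-methyl-6-methylidene-2-oxo-2,4,5,6,7,8,9,11a-octahydrocyclodeca[b]furan-9-yl acetate | C=C1CCC2=C(CO[Si](C)(C)C(C)(C)C)C(=O)O[C@@H]2/C=C(/C)[C@@H](OC(C)=O)C[C@H]1O | intermediate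
16 | (7R,9S,10Z,11aR)-7-hydroxy-3-(hydroxymethyl)-10-methyl-6-methylidene-2-oxo-2,4,5,6,7,8,9,11a-octahydrocyclodeca[b]furan-9-yl acetate | C=C1CCC2=C(CO)C(=O)O[C@@H]2/C=C(/C)[C@@H](OC(C)=O)C[C@H]1O | intermediate
17 | [(7R,9S,10Z,11aR)-9-acetoxy-7-hydroxy-10-methyl-6-methylidene-2-oxo-2,4,5,6,7,8,9,11a-octahydrocyclodeca[b]furan-3-yl]methyl acetate; (1R,3S,6R,4Z)-3,13-diacetoxy-1-hydroxygermacra-4,7(11),10(14)-trien-12,6-olide | C=C1CCC2=C(COC(C)=O)C(=O)O[C@@H]2/C=C(/C)[C@@H](OC(C)=O)C[C@H]1O | target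

**Step count**

Total: 12 steps. Longest linear sequence: 10 steps (steps 1–5 and 8–12 from carvone); steps 6–7 are a two-step side branch.

**Three steps most likely to fail**

Step 10 (the new electrochemical ring expansion). Zerovalent nickel may instead ionise the allylic lactone or acetate, or the alkenylnickel may simply be protonated. The fallback sets out from 10 and returns at 13. Ph3P/I2/Et3N in MeCN converts the β-keto ester into methyl (2Z)-6-[(5S,7R)-5-acetoxy-4-methyl-2-oxo-2,5,6,7-tetrahydrooxepin-7-yl]-2-{[(tert-butyldimethylsilyl)oxy]methyl}-3-iodohepta-2,6-dienoate F7. Iodine–magnesium exchange with iPrMgCl·LiCl in THF at −40 °C gives the ester-chelated alkenylmagnesium, which adds to the lactone carbonyl in the same seven-membered mode; aqueous work-up opens the hemiketal 12 to 13. Both operations are known polar chemistry.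

Step 5 (Baeyer–Villiger oxidation of a conjugated enone next to a second alkene). Epoxidation of the exocyclic alkene or vinyl migration could compete. The fallback sets out from 1 and returns at 6; it makes the ketone non-conjugated before oxidation and postpones the chlorination, because sulfur nucleophiles would attack the allylic chloride.
- Luche reduction of 1 gives (1R,5R)-cis-carveol F1.
- Mitsunobu reaction with AcOH gives (1S,5R)-trans-carveyl acetate F2.
- CrO3/3,5-dimethylpyrazole gives (1S,5R)-2-methyl-4-oxo-5-(prop-1-en-2-yl)cyclohex-2-en-1-yl acetate F3.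
- PhSO2Na in AcOH adds to the enone to give (1S,5R)-2-methyl-4-oxo-2-(phenylsulfonyl)-5-(prop-1-en-2-yl)cyclohexyl acetate F4.
- Oxone (KHSO5) oxidises this saturated ketone to (5S,7R)-4-methyl-2-oxo-4-(phenylsulfonyl)-7-(prop-1-en-2-yl)oxepan-5-yl acetate F5 without touching the isopropenyl group.
- DBU expels benzenesulfinate to give (5S,7R)-4-methyl-2-oxo-7-(prop-1-en-2-yl)-2,5,6,7-tetrahydrooxepin-5-yl acetate F6.
- Ca(OCl)2/CO2 chlorination of the isopropenyl group then gives 6.

Step 11 (directed reduction). Hydride may arrive from outside the ring and give the C6 epimer, or conjugate reduction may interfere. The fallback sets out from 13 and returns at 16; it ties the hydride to the C1 oxygen covalently. Me2SiHCl/imidazole gives methyl (2Z)-2-[(3Z,5S,7R)-5-acetoxy-7-[(dimethylsilyl)oxy]-4-methyl-8-methylidene-2-oxocyclodec-3-en-1-ylidene]-3-[(tert-butyldimethylsilyl)oxy]propanoate F8. Catalytic nBu4NF in THF at −20 °C triggers intramolecular hydrosilylation of the C6 ketone to the cyclic dimethylsilylene acetal of diol 14 (C1–O–SiMe2–O–C6) F9, with the same facial sense as in step 11. HF·pyridine then frees 14, which lactonises to 15 and is desilylated to 16.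

**Further compounds**

F1 | step 5 | (1R,5R)-cis-carveol | CC1=CC[C@H](C[C@H]1O)C(C)=C
F2 | step 5 | (1S,5R)-trans-carveyl acetate | CC1=CC[C@H](C[C@@H]1OC(C)=O)C(C)=C
F3 | step 5 | (1S,5R)-2-methyl-4-oxo-5-(prop-1-en-2-yl)cyclohex-2-en-1-yl acetate | CC1=CC(=O)[C@H](C[C@@H]1OC(C)=O)C(C)=C
F4 | step 5 | (1S,5R)-2-methyl-4-oxo-2-(phenylsulfonyl)-5-(prop-1-en-2-yl)cyclohexyl acetate (C2 epimers) | CC1(CC(=O)[C@H](C[C@@H]1OC(C)=O)C(C)=C)S(=O)(=O)c1ccccc1
F5 | step 5 | (5S,7R)-4-methyl-2-oxo-4-(phenylsulfonyl)-7-(prop-1-en-2-yl)oxepan-5-yl acetate (C4 epimers) | CC1(CC(=O)O[C@H](C[C@@H]1OC(C)=O)C(C)=C)S(=O)(=O)c1ccccc1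
F6 | step 5 | (5S,7R)-4-methyl-2-oxo-7-(prop-1-en-2-yl)-2,5,6,7-tetrahydrooxepin-5-yl acetate | CC1=CC(=O)O[C@H](C[C@@H]1OC(C)=O)C(C)=C
F7 | step 10 | methyl (2Z)-6-[(5S,7R)-5-acetoxy-4-methyl-2-oxo-2,5,6,7-tetrahydrooxepin-7-yl]-2-{[(tert-butyldimethylsilyl)oxy]methyl}-3-iodohepta-2,6-dienoate | CC1=CC(=O)O[C@H](C[C@@H]1OC(C)=O)C(=C)CC/C(I)=C(\CO[Si](C)(C)C(C)(C)C)C(=O)OC
F8 | step 11 | methyl (2Z)-2-[(3Z,5S,7R)-5-acetoxy-7-[(dimethylsilyl)oxy]-4-methyl-8-methylidene-2-oxocyclodec-3-en-1-ylidene]-3-[(tert-butyldimethylsilyl)oxy]propanoate | C=C1CC/C(=C(\CO[Si](C)(C)C(C)(C)C)C(=O)OC)C(=O)/C=C(/C)[C@@H](OC(C)=O)C[C@H]1O[SiH](C)C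
F9 | step 11 | cyclic dimethylsilylene acetal of diol 14 (C1–O–SiMe2–O–C6) | C=C1CC/C(=C(\CO[Si](C)(C)C(C)(C)C)C(=O)OC)[C@H]2/C=C(/C)[C@@H](OC(C)=O)C[C@H]1O[Si](C)(C)O2
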